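3 questions stand on this flask, and we serve them with one ratio.

| flask | substrate | coupling partner | remark | time |
|---|---|---|---|---|
| cedar | 0.050 M | 0.050 M | the very flask that is asked about, followed so far |  |
| oak | 0.075 M | 0.050 M | run made earlier |  |
| flask | 0.050 M | 0.0500 M |  | 30 h |

- cedar (time / h: single product / %, double product / %, substrate / %): 1.33: 11.7, 0.9, 88.4; 2.50: 19.1, 0, 79.9; 4.00: 25.5, 0.3, 71.8; 8.00: 38.2, 0.5, 55.2; 15.0: 47.9, 0.2, 38.7
- oak (time / h: single product / %, double product / %, substrate / %): 6.00: 29.8, 0.8, 65.3; 12.0: 40.3, 0, 52.2; 20.0: 44.8, 0.1, 44.3; 25.0: 47.1, 0.3, 40.2; 30.0: 48.1, 0, 37.4

(standard deviation of a reading: 0.5 percentage points)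

1. equivalents of coupling partner to substrate, everything else as given, that leave most single product at 30 h
2. the amount of single product then, in percent of the substrate charged
3. the amount of single product with the amounts as given

- a species is counted by the substrate in it: one side product counts as two
- reactions considered so far: substrate + coupling partner -> single product; coupling partner + single product -> double product; coupling partner + double product <-> triple product; coupling partner <-> dormant form; substrate + double product -> side product

1. In cedar at 8.00 h, double product reads 0.5%, yet 6.60% of the substrate is unaccounted for. We read that as side product: each double product formed soon takes a substrate.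

2. So two events count. The first turns a substrate into single product. The second removes a single product and a substrate. Each uses one coupling partner, so c_partner cancels from their ratio: single product is made over used at c_substrate/(s·c_single).

3. Here s, the selectivity factor, is the rate constant of the second event over that of the first. Between 4.00 h and 15.0 h, cedar gains 0.677 single product per substrate lost. That gain equals (1−r)/(1+r), with r = s·c_single/c_substrate. Taking the concentrations at 8.00 h gives the reading s = 0.279. Oak, with other charges, reads 0.306 the same way.

4. Our own reckoning: cedar's charges are equal, each substrate lost costs one partner, and both events take substrate, so the slope of 1/c_substrate should go as 1+r. Cedar's readings from 8.00 h to 15.0 h give a slope of 0.0870 h⁻¹ per unit of 1+r. Holding r at its value of 0.345 at 15.0 h gives 23.1% substrate and 55.5% single product at 30 h, so r ends near 0.671. The mean of these two r then gives 22.0% substrate and about 53.4% single product. Made over used is then 1.48, still above one, so a little extra partner should pay.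

5. The forecast, with a ratio of 0.27, says 53.5%, and 55% at 1.12 equiv. Its ground: “Double product is trapped quickly by substrate.”

The flask gives 53.4%, and 54.1% at 1.15 equiv.

    substrate + coupling partner → single product (k = 2.90 M⁻¹ h⁻¹)
    coupling partner + single product → double product (k = 0.860 M⁻¹ h⁻¹)
    coupling partner + double product ⇌ triple product (K = 160 M⁻¹, k = 5.00 M⁻¹ h⁻¹)
    coupling partner ⇌ dormant form (K = 0.580, k = 1.10 h⁻¹)
    substrate + double product → side product (k = 41.0 M⁻¹ h⁻¹)

At 30.0 h the flask made single product 1.39 times as fast as it used it up, and s applied to its 22.0% substrate and 53.4% single product gives 1.48. A neighbouring flask with 0.085 M of coupling partner ended at 1.83% substrate and 47.3% single product, where the same ratio stands below one, at 0.139.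

(The runs are simulated with made-up constants; noise was put on by code.)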